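The ratio of reagent to starting material charged is 0.947 in this flask as in both earlier runs. If each unit of target takes one unit of reagent, the reagent charge bounds the target at that ratio, and lower still if the second substrate takes reagent too.

all flasks: starting material 1.5 M; reagent 1.42 M

|  | second substrate | free catalyst | remark | time |
|---|---|---|---|---|
| summer | 1.5 M (in portions, 4) | 100 mM | run made earlier; portions every 8.0 min |  |
| winter | 1.5 M (in portions, 4) | 160 mM | run made earlier; portions every 8.0 min |  |
| flask | 1.50 M (in portions, 4) | 75 mM | the portions of second substrate follow each other after 8.0 min, the first at the start | 4.0 h |

| run | time / h | starting material / % | target / % |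
|---|---|---|---|
| summer | 0.500 | 25.8 | 69.8 |
| summer | 1.00 | 20.0 | 76.9 |
| summer | 1.33 | 20.1 | 76.7 |
| summer | 2.00 | 19.3 | 76.7 |
| summer | 2.50 | 19.0 | 76.4 |
| winter | 0.200 | 29.6 | 63.2 |
| winter | 0.667 | 16.6 | 78.1 |
| winter | 1.00 | 15.9 | 78.3 |
| winter | 1.50 | 15.6 | 79.0 |
| winter | 2.50 | 15.4 | 79.5 |

(readings scatter by 0.5 percentage points)

- which holds at 4.0 h: what has brought the reaction to rest, or that it has not come to rest (all of the starting material has reacted / no working catalyst is left / forward and back rates have come level / it is still moving / the reagent has run out first)
- part of the starting material gone at 4.0 h
- the target standing at 4.0 h, as a percentage of the starting material charged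
- the catalyst intermediate A standing at 4.0 h, as a percentage of the starting material charged

- the earlier runs were read with a standard deviation of 0.5 percentage points
- the reaction counts as stopped when no species that holds the starting material changes by six tenths of a point or more over the second half of the time
- what has gone from starting material into another species counts as reacted, even if it can come back

The table can be read summer against winter, row by row. The target levels off by about 1.00 h in summer and 0.667 h in winter. Those times stand at 1.50 to one while the loadings of free catalyst stand at 1.60 to one, so, as far as these spaced readings show, the time runs roughly inversely with loading. The flask, at 75 mM, should then stop near 1.33 h, earlier than 4.0 h.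

The last rows give the target per catalyst charged as 11.5 in summer and 7.45 in winter, so the two runs do not share one number of turnovers to target. The same target per reagent charged reads 80.7 % and 84.0 %, which moves by 3.3 percentage points across that change in loading.

My reckoning is therefore that the reagent is the limiting reagent, shared out between the two substrates. A straight line through the two readings gives 79.3 % at the flask's loading. This is the reagent share σ, target formed per reagent charged with the charge taken as used up, one flat mean standing in for a curve that changes along the run. The flask's target is then σ times the ratio, 75.1 %, and if the whole gap between the runs is taken as the error of the flat mean, it is good to 3.1 points.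

The forecast says no working catalyst is left, with 78 % gone, 75 % target and 3 % catalyst intermediate A, holding that “the catalyst most likely dies”.

The flask gives: the reagent has run out first, 78.6 % gone, 75.6 % target, 3.04 % catalyst intermediate A.

    starting material + free catalyst ⇌ catalyst intermediate A (K = 32.0 /M, k = 0.190 /M/s)
    reagent + catalyst intermediate A → free catalyst + target (k = 0.0140 /M/s)
    second substrate + free catalyst ⇌ catalyst intermediate B (K = 1.70 /M, k = 0.270 /M/s)
    reagent + catalyst intermediate B → free catalyst + second product (k = 0.0340 /M/s)
    2 catalyst intermediate B ⇌ resting dimer, settled at all times (K = 100 /M)

At 4.00 h the flask holds 0 % of its reagent. Target and second product together come to 1.42 M against 1.42 M charged, and σ stands at 79.8 % beside the reckoned 79.3 %. The neighbouring flask with 0.35 M of reagent, reckoned with the same σ, should give 18.5 % target. It gives 21.1 %, with 0 % of its reagent left, so σ there is 90.3 %.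

(Readings and results were computed with constants of no real substance, and the scatter is random.)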